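**Retrosynthetic overview**
1. The 8-O-ester and the 13-O-acetate are put on last; no C–C bond is made after the ring closure.
2. The ten-membered carbocycle and the butenolide come from one Ni/Cr-mediated C6–C7 closure of an open-chain (Z)-β-triflyloxy enoate onto an epoxy aldehyde; the chromium alkoxide lactonises onto the cis CO2Me in the same flask.
3. Both oxiranes are made on the open chain before that: C4–C5 by Sharpless epoxidation, C1–C2 by Shi epoxidation.
4. The chain comes from a Cu-catalysed alkyne/allyl bromide coupling (C2–C3) plus Lindlar reduction, a crossed Claisen/enol triflation (C7–C11), and an asymmetric glyoxylate-ene reaction of 2-methylbut-1-en-3-yne (C8).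
5. Ring order: C4–C5 oxirane, then C1–C2 oxirane, then carbocycle and butenolide together.

Assumption: the SMILES is read as (1R,2S,4R,5R,6S,8S) in germacrane numbering (ring C1–C10; C11 on C7 carries C12 = lactone C=O closed to O6 and C13 = CH2OAc; C14 = exocyclic CH2 on C10; C15 = CH3 on C4), used for all ring compounds; TBS = tert-butyldimethylsilyl, Tf = trifluoromethanesulfonyl.

**Step 1**
Reactants: 1 2-methylbut-1-en-3-yne; 2 ethyl glyoxylate (ethyl 2-oxoacetate)
Product: 3 ethyl (2S)-2-hydroxy-4-methylidenehex-5-ynoate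
Conditions: 1 (3 equiv), [Cu((S,S)-tBu-box)](SbF6)2 (5 mol%; box = 2,2'-(propane-2,2-diyl)bis(4-tert-butyl-4,5-dihydro-1,3-oxazole)), CH2Cl2, 0 °C to rt
Reagents that add atoms: none
Why: Lewis-acid-catalysed carbonyl-ene (glyoxylate-ene) reaction: the CH3 of 1 is the only allylic C–H, so the C–C bond forms at the terminal CH2 and the alkene moves to the exocyclic position, while the square-planar copper–glyoxylate chelate of the (S,S)-ligand leaves the Si face of the aldehyde open and sets C8 (C2 of 3) as S.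

**Step 2**
Reactants: 3 ethyl (2S)-2-hydroxy-4-methylidenehex-5-ynoate
Product: 4 ethyl (2S)-2-[(tert-butyldimethylsilyl)oxy]-4-methylidenehex-5-ynoate
Conditions: TBSCl, imidazole, DMF, rt
Reagents that add atoms: tert-butyldimethylsilyl chloride, CC(C)(C)[Si](C)(C)Cl
Why: Standard silyl ether formation (substitution at silicon) that masks the C8 hydroxyl for the enolate chemistry to come without touching the stereocentre.

**Step 3**
Reactants: 5 methyl 3-hydroxypropanoate
Product: 6 methyl 3-[(tert-butyldimethylsilyl)oxy]propanoate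
Conditions: TBSCl, imidazole, CH2Cl2, 0 °C to rt
Reagents that add atoms: tert-butyldimethylsilyl chloride, CC(C)(C)[Si](C)(C)Cl
Why: Standard silylation of a primary alcohol, giving the C11–C13 building block with O13 protected against β-elimination problems of a free alkoxide.

**Step 4**
Reactants: 4 ethyl (2S)-2-[(tert-butyldimethylsilyl)oxy]-4-methylidenehex-5-ynoate; 6 methyl 3-[(tert-butyldimethylsilyl)oxy]propanoate
Product: 8 methyl (4S)-4-[(tert-butyldimethylsilyl)oxy]-2-{[(tert-butyldimethylsilyl)oxy]methyl}-6-methylidene-3-oxooct-7-ynoate (both C2 epimers), via lithium ester enolate 7 (not isolated)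
Conditions: 6 (2.6 equiv), LiN(iPr)2 (2.5 equiv), THF, −78 °C; then 4, −78 to −40 °C; aq. NH4Cl
Reagents that add atoms: none
Why: Crossed Claisen condensation: the preformed enolate 7 attacks the activated α-silyloxy ester of 4 and the β-keto ester is protected as its enolate until the quench, while C8 keeps its configuration because no free amide base is left to remove the less acidic α-silyloxy C–H at −78 °C.

**Step 5**
Reactants: 8 methyl (4S)-4-[(tert-butyldimethylsilyl)oxy]-2-{[(tert-butyldimethylsilyl)oxy]methyl}-6-methylidene-3-oxooct-7-ynoate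
Product: 10 methyl (2Z,4S)-4-[(tert-butyldimethylsilyl)oxy]-2-{[(tert-butyldimethylsilyl)oxy]methyl}-6-methylidene-3-[(trifluoromethanesulfonyl)oxy]oct-2-en-7-ynoate, via chelated lithium enolate 9 (not isolated)
Conditions: LiN(SiMe3)2 (1.05 equiv), THF, −78 °C; then N-(5-chloropyridin-2-yl)-1,1,1-trifluoro-N-(trifluoromethanesulfonyl)methanesulfonamide, −78 to 0 °C
Reagents that add atoms: N-(5-chloropyridin-2-yl)-1,1,1-trifluoro-N-(trifluoromethanesulfonyl)methanesulfonamide, FC(F)(F)S(=O)(=O)N(c1ccc(Cl)cn1)S(=O)(=O)C(F)(F)F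
Why: Enol triflate formation by O-sulfonylation of a lithium enolate: lithium bridges the enolate oxygen and the ester carbonyl (chelated Z-enolate 9), so the triflate ends up cis to CO2Me as needed later for lactonisation, and only the doubly activated C11–H is removed so C8 is untouched.

**Step 6**
Reactants: 11 3-methylbut-2-en-1-yl acetate (prenyl acetate)
Product: 12 (2E)-4-hydroxy-3-methylbut-2-en-1-yl acetate
Conditions: SeO2 (0.3 equiv), t-BuOOH, CH2Cl2, rt
Reagents that add atoms: tert-butyl hydroperoxide, CC(C)(C)OO; selenium dioxide (catalytic oxygen carrier), O=[Se]=O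
Why: Riley allylic oxidation (ene reaction of SeO2 followed by a 2,3-sigmatropic shift), which hydroxylates the methyl group trans to the CH2OAc chain and so gives the (E)-allylic alcohol.

**Step 7**
Reactants: 12 (2E)-4-hydroxy-3-methylbut-2-en-1-yl acetate
Product: 13 (2E)-4-bromo-3-methylbut-2-en-1-yl acetate
Conditions: CBr4, PPh3, CH2Cl2, 0 °C
Reagents that add atoms: carbon tetrabromide, BrC(Br)(Br)Br
Why: Appel reaction: bromide displaces the alkoxyphosphonium at the primary allylic carbon by SN2 with retention of the (E)-alkene.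

**Step 8**
Reactants: 13 (2E)-4-bromo-3-methylbut-2-en-1-yl acetate
Product: 14 (2E)-4-bromo-3-methylbut-2-en-1-ol
Conditions: iBu2AlH (2.2 equiv), CH2Cl2, −78 °C; aq. potassium sodium tartrate
Reagents that add atoms: none
Why: Hydride reduction of the acetate (to the aluminium alkoxide of 14 and ethanol) at −78 °C, where the allylic bromide is inert; a base-free deacetylation that keeps the (E)-alkene.

**Step 9**
Reactants: 10 methyl (2Z,4S)-4-[(tert-butyldimethylsilyl)oxy]-2-{[(tert-butyldimethylsilyl)oxy]methyl}-6-methylidene-3-[(trifluoromethanesulfonyl)oxy]oct-2-en-7-ynoate; 14 (2E)-4-bromo-3-methylbut-2-en-1-ol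
Product: 15 methyl (2Z,4S,10E)-4-[(tert-butyldimethylsilyl)oxy]-2-{[(tert-butyldimethylsilyl)oxy]methyl}-12-hydroxy-10-methyl-6-methylidene-3-[(trifluoromethanesulfonyl)oxy]dodeca-2,10-dien-7-ynoate
Conditions: CuI (20 mol%), K2CO3, DMF, rt
Reagents that add atoms: none
Why: Copper-catalysed alkynylation of an allylic halide (copper acetylide, SN2 at the primary allylic bromide), which joins C2 to C3 with retention of the (E)-alkene and tolerates the free hydroxyl and the enol triflate.

**Step 10**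
Reactants: 15 methyl (2Z,4S,10E)-4-[(tert-butyldimethylsilyl)oxy]-2-{[(tert-butyldimethylsilyl)oxy]methyl}-12-hydroxy-10-methyl-6-methylidene-3-[(trifluoromethanesulfonyl)oxy]dodeca-2,10-dien-7-ynoate
Product: 16 methyl (2Z,4S,7Z,10E)-4-[(tert-butyldimethylsilyl)oxy]-2-{[(tert-butyldimethylsilyl)oxy]methyl}-12-hydroxy-10-methyl-6-methylidene-3-[(trifluoromethanesulfonyl)oxy]dodeca-2,7,10-trienoate
Conditions: H2 (1 atm), Pd/CaCO3 poisoned with Pb(OAc)2, quinoline, EtOAc, rt
Reagents that add atoms: none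
Why: Lindlar semihydrogenation: syn delivery of H2 to the enyne triple bond on the poisoned palladium surface gives the (Z)-C1=C2 alkene and stops there; no stereocentre is formed.

**Step 11**
Reactants: 16 methyl (2Z,4S,7Z,10E)-4-[(tert-butyldimethylsilyl)oxy]-2-{[(tert-butyldimethylsilyl)oxy]methyl}-12-hydroxy-10-methyl-6-methylidene-3-[(trifluoromethanesulfonyl)oxy]dodeca-2,7,10-trienoate
Product: 17 methyl (2Z,4S,7Z)-4-[(tert-butyldimethylsilyl)oxy]-2-{[(tert-butyldimethylsilyl)oxy]methyl}-9-[(2R,3R)-3-(hydroxymethyl)-2-methyloxiran-2-yl]-6-methylidene-3-[(trifluoromethanesulfonyl)oxy]nona-2,7-dienoate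
Conditions: Ti(OiPr)4 (10 mol%), D-(−)-diethyl tartrate (12 mol%), t-BuOOH, 4 Å MS, CH2Cl2, −20 °C
Reagents that add atoms: tert-butyl hydroperoxide, CC(C)(C)OO
Why: Sharpless asymmetric epoxidation: only the alkene bearing the allylic hydroxyl reacts inside the titanium tartrate complex, and D-(−)-diethyl tartrate delivers oxygen to the face that gives the (2R,3R)-epoxy alcohol (C4 R, C5 R), the mirror image of the (2S,3S) products that geraniol-type (E)-alcohols give with the L-(+)-ester.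

**Step 12**
Reactants: 17 methyl (2Z,4S,7Z)-4-[(tert-butyldimethylsilyl)oxy]-2-{[(tert-butyldimethylsilyl)oxy]methyl}-9-[(2R,3R)-3-(hydroxymethyl)-2-methyloxiran-2-yl]-6-methylidene-3-[(trifluoromethanesulfonyl)oxy]nona-2,7-dienoate
Product: 18 methyl (2Z,4S)-4-[(tert-butyldimethylsilyl)oxy]-2-{[(tert-butyldimethylsilyl)oxy]methyl}-6-[(2R,3S)-3-{[(2R,3R)-3-(hydroxymethyl)-2-methyloxiran-2-yl]methyl}oxiran-2-yl]-3-[(trifluoromethanesulfonyl)oxy]hepta-2,6-dienoate
Conditions: D-glucose-derived spiro N-(4-methylphenyl)oxazolidinone ketone of Shi (25 mol%), KHSO5 (as 2KHSO5·KHSO4·K2SO4, 1.8 equiv), K2CO3, Bu4NHSO4 (cat.), DME/dimethoxymethane–aq. buffer pH 8, 0 °C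
Reagents that add atoms: potassium peroxymonosulfate, [K+].[O-]S(=O)(=O)OO
Why: Shi asymmetric epoxidation by a chiral dioxirane: the oxazolidinone ketone made for cis-alkenes reacts at the electron-rich (Z)-disubstituted end of the conjugated diene with the vinyl group as π-director beside the oxazolidinone in the spiro transition state, oxygen transfer is concerted so the cis geometry is kept, and the D-glucose-derived catalyst gives the (1R,2S)-oxirane, the same sense as its (1R,2S)-cis-β-methylstyrene oxide.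

**Step 13**
Reactants: 18 methyl (2Z,4S)-4-[(tert-butyldimethylsilyl)oxy]-2-{[(tert-butyldimethylsilyl)oxy]methyl}-6-[(2R,3S)-3-{[(2R,3R)-3-(hydroxymethyl)-2-methyloxiran-2-yl]methyl}oxiran-2-yl]-3-[(trifluoromethanesulfonyl)oxy]hepta-2,6-dienoate
Product: 19 methyl (2Z,4S)-4-[(tert-butyldimethylsilyl)oxy]-2-{[(tert-butyldimethylsilyl)oxy]methyl}-6-[(2R,3S)-3-{[(2R,3S)-3-formyl-2-methyloxiran-2-yl]methyl}oxiran-2-yl]-3-[(trifluoromethanesulfonyl)oxy]hepta-2,6-dienoate
Conditions: TEMPO (10 mol%), PhI(OAc)2, CH2Cl2, rt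
Reagents that add atoms: none
Why: Nitroxyl-catalysed (oxoammonium) oxidation of the primary epoxy alcohol to the aldehyde under non-basic conditions that leave both oxiranes, the enol triflate and the α-oxiranyl centre untouched (its descriptor changes from R to S only because CHO now outranks C4).

**Step 14**
Reactants: 19 methyl (2Z,4S)-4-[(tert-butyldimethylsilyl)oxy]-2-{[(tert-butyldimethylsilyl)oxy]methyl}-6-[(2R,3S)-3-{[(2R,3S)-3-formyl-2-methyloxiran-2-yl]methyl}oxiran-2-yl]-3-[(trifluoromethanesulfonyl)oxy]hepta-2,6-dienoate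
Product: 22 (1R,2S,4R,5R,6S,8S)-8,13-bis[(tert-butyldimethylsilyl)oxy]-1,2:4,5-diepoxygermacra-7(11),10(14)-dien-12,6-olide, via alkenylchromium dichloride 20 (not isolated), via macrocyclic chromium alkoxide 21 (not isolated)
Conditions: CrCl2 (10 equiv), NiCl2 (0.1 equiv), DMF–THF, 19 added by syringe pump to 0.003 M, rt; aq. NH4Cl
Reagents that add atoms: none
Why: Nozaki–Hiyama–Kishi coupling: zerovalent nickel inserts into the alkenyl triflate, transmetalation gives the alkenyl species 20 of trivalent chromium, which adds to the tethered aldehyde at high dilution to close the ten-membered carbocycle, and the alkoxide 21, held cis to CO2Me on C7=C11, lactonises at once to the butenolide, so both rings form in one flask; C6 is set as S because C7 adds anti to the oxirane C5–O bond while the forming ring pushes the bulky O–Cr group outward (between H5 and the oxirane oxygen), the 5,6-threo sense I expect by analogy with related chromium-mediated ten-membered closures onto 4,5-epoxy aldehydes.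

**Step 15**
Reactants: 22 (1R,2S,4R,5R,6S,8S)-8,13-bis[(tert-butyldimethylsilyl)oxy]-1,2:4,5-diepoxygermacra-7(11),10(14)-dien-12,6-olide
Product: 23 (1R,2S,4R,5R,6S,8S)-1,2:4,5-diepoxy-8,13-dihydroxygermacra-7(11),10(14)-dien-12,6-olide
Conditions: HF·pyridine, excess pyridine, THF, 0 °C to rt
Reagents that add atoms: none
Why: Fluoride-mediated desilylation buffered with pyridine removes both silyl ethers; the buffered reagent should spare the oxiranes and the lactone and no stereocentre is involved.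

**Step 16**
Reactants: 23 (1R,2S,4R,5R,6S,8S)-1,2:4,5-diepoxy-8,13-dihydroxygermacra-7(11),10(14)-dien-12,6-olide
Product: 24 (1R,2S,4R,5R,6S,8S)-13-acetoxy-1,2:4,5-diepoxy-8-hydroxygermacra-7(11),10(14)-dien-12,6-olide
Conditions: Ac2O (1.1 equiv), 2,4,6-collidine, CH2Cl2, −20 °C
Reagents that add atoms: acetic anhydride, CC(=O)OC(C)=O
Why: Selective acylation: with one equivalent of anhydride and a hindered pyridine base at low temperature the primary allylic 13-OH is acetylated much faster than the secondary 8-OH next to the tetrasubstituted alkene.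

**Step 17**
Reactants: 25 ethyl 2-(hydroxymethyl)prop-2-enoate
Product: 26 ethyl 2-{[(tert-butyldimethylsilyl)oxy]methyl}prop-2-enoate
Conditions: TBSCl, imidazole, CH2Cl2, 0 °C to rt
Reagents that add atoms: tert-butyldimethylsilyl chloride, CC(C)(C)[Si](C)(C)Cl
Why: Standard silylation of the primary allylic alcohol so that the acid made from it cannot acylate itself.

**Step 18**
Reactants: 26 ethyl 2-{[(tert-butyldimethylsilyl)oxy]methyl}prop-2-enoate
Product: 27 2-{[(tert-butyldimethylsilyl)oxy]methyl}prop-2-enoic acid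
Conditions: LiOH, THF/H2O, 0 °C to rt; then 1 M HCl to pH 3
Reagents that add atoms: lithium hydroxide, [Li+].[OH-]
Why: Saponification (acyl–oxygen cleavage by hydroxide) of the ethyl ester, which the silyl ether survives.

**Step 19**
Reactants: 24 (1R,2S,4R,5R,6S,8S)-13-acetoxy-1,2:4,5-diepoxy-8-hydroxygermacra-7(11),10(14)-dien-12,6-olide; 27 2-{[(tert-butyldimethylsilyl)oxy]methyl}prop-2-enoic acid
Product: 29 (1R,2S,4R,5R,6S,8S)-13-acetoxy-8-[(2-{[(tert-butyldimethylsilyl)oxy]methyl}prop-2-enoyl)oxy]-1,2:4,5-diepoxygermacra-7(11),10(14)-dien-12,6-olide, via mixed Yamaguchi anhydride 28 (not isolated)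
Conditions: 27, 2,4,6-trichlorobenzoyl chloride, Et3N, toluene, rt; then 24, DMAP, rt
Reagents that add atoms: none
Why: Yamaguchi esterification: DMAP attacks the mixed anhydride 28 and the acylpyridinium acylates the secondary 8-OH with retention at C8, since the C8–O bond is never broken.

**Step 20**
Reactants: 29 (1R,2S,4R,5R,6S,8S)-13-acetoxy-8-[(2-{[(tert-butyldimethylsilyl)oxy]methyl}prop-2-enoyl)oxy]-1,2:4,5-diepoxygermacra-7(11),10(14)-dien-12,6-olide
Product: 30 (1R,2S,4R,5R,6S,8S)-13-acetoxy-1,2:4,5-diepoxy-8-{[2-(hydroxymethyl)prop-2-enoyl]oxy}germacra-7(11),10(14)-dien-12,6-olide (CNP0233746.1)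
Conditions: HF·pyridine, excess pyridine, THF, 0 °C
Reagents that add atoms: none
Why: Fluoride-mediated cleavage of the primary allylic silyl ether under buffered conditions chosen to spare the acetate, both esters and both oxiranes, giving the target.

**Compound list**
1 | 2-methylbut-1-en-3-yne | C=C(C)C#C | starting material
2 | ethyl glyoxylate | CCOC(=O)C=O | starting material
3 | ethyl (2S)-2-hydroxy-4-methylidenehex-5-ynoate | CCOC(=O)[C@@H](O)CC(=C)C#C | intermediate
4 | ethyl (2S)-2-[(tert-butyldimethylsilyl)oxy]-4-methylidenehex-5-ynoate | CCOC(=O)[C@@H](O[Si](C)(C)C(C)(C)C)CC(=C)C#C | intermediate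
5 | methyl 3-hydroxypropanoate | COC(=O)CCO | starting material
6 | methyl 3-[(tert-butyldimethylsilyl)oxy]propanoate | COC(=O)CCO[Si](C)(C)C(C)(C)C | intermediate
7 | lithium enolate of 6 | [Li]OC(OC)=CCO[Si](C)(C)C(C)(C)C | intermediate (not isolated)
8 | methyl (4S)-4-(TBSO)-2-(TBSOCH2)-6-methylidene-3-oxooct-7-ynoate, both C2 epimers | COC(=O)C(CO[Si](C)(C)C(C)(C)C)C(=O)[C@@H](O[Si](C)(C)C(C)(C)C)CC(=C)C#C | intermediate
9 | chelated lithium (Z)-enolate of 8 | COC(=O)/C(CO[Si](C)(C)C(C)(C)C)=C(O[Li])/[C@@H](O[Si](C)(C)C(C)(C)C)CC(=C)C#C | intermediate (not isolated)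
10 | methyl (2Z,4S)-4-(TBSO)-2-(TBSOCH2)-6-methylidene-3-(TfO)oct-2-en-7-ynoate | COC(=O)/C(CO[Si](C)(C)C(C)(C)C)=C(OS(=O)(=O)C(F)(F)F)/[C@@H](O[Si](C)(C)C(C)(C)C)CC(=C)C#C | intermediate
11 | 3-methylbut-2-en-1-yl acetate | CC(C)=CCOC(C)=O | starting material
12 | (2E)-4-hydroxy-3-methylbut-2-en-1-yl acetate | CC(=O)OC/C=C(\C)CO | intermediate
13 | (2E)-4-bromo-3-methylbut-2-en-1-yl acetate | CC(=O)OC/C=C(\C)CBr | intermediate
14 | (2E)-4-bromo-3-methylbut-2-en-1-ol | OC/C=C(\C)CBr | intermediate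
15 | methyl (2Z,4S,10E)-4-(TBSO)-2-(TBSOCH2)-12-hydroxy-10-methyl-6-methylidene-3-(TfO)dodeca-2,10-dien-7-ynoate | COC(=O)/C(CO[Si](C)(C)C(C)(C)C)=C(OS(=O)(=O)C(F)(F)F)/[C@@H](O[Si](C)(C)C(C)(C)C)CC(=C)C#CC/C(C)=C/CO | intermediate
16 | methyl (2Z,4S,7Z,10E)-4-(TBSO)-2-(TBSOCH2)-12-hydroxy-10-methyl-6-methylidene-3-(TfO)dodeca-2,7,10-trienoate | COC(=O)/C(CO[Si](C)(C)C(C)(C)C)=C(OS(=O)(=O)C(F)(F)F)/[C@@H](O[Si](C)(C)C(C)(C)C)CC(=C)/C=C\C/C(C)=C/CO | intermediate
17 | methyl (2Z,4S,7Z)-4-(TBSO)-2-(TBSOCH2)-9-[(2R,3R)-3-(hydroxymethyl)-2-methyloxiran-2-yl]-6-methylidene-3-(TfO)nona-2,7-dienoate | COC(=O)/C(CO[Si](C)(C)C(C)(C)C)=C(OS(=O)(=O)C(F)(F)F)/[C@@H](O[Si](C)(C)C(C)(C)C)CC(=C)/C=C\C[C@@]1(C)O[C@@H]1CO | intermediate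
18 | methyl (2Z,4S)-4-(TBSO)-2-(TBSOCH2)-6-[(2R,3S)-3-{[(2R,3R)-3-(hydroxymethyl)-2-methyloxiran-2-yl]methyl}oxiran-2-yl]-3-(TfO)hepta-2,6-dienoate | COC(=O)/C(CO[Si](C)(C)C(C)(C)C)=C(OS(=O)(=O)C(F)(F)F)/[C@@H](O[Si](C)(C)C(C)(C)C)CC(=C)[C@H]1O[C@H]1C[C@@]2(C)O[C@@H]2CO | intermediate
19 | methyl (2Z,4S)-4-(TBSO)-2-(TBSOCH2)-6-[(2R,3S)-3-{[(2R,3S)-3-formyl-2-methyloxiran-2-yl]methyl}oxiran-2-yl]-3-(TfO)hepta-2,6-dienoate | COC(=O)/C(CO[Si](C)(C)C(C)(C)C)=C(OS(=O)(=O)C(F)(F)F)/[C@@H](O[Si](C)(C)C(C)(C)C)CC(=C)[C@H]1O[C@H]1C[C@@]2(C)O[C@@H]2C=O | intermediate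
20 | alkenylchromium dichloride from 19 (CrCl2 in place of OTf at C7) | COC(=O)/C(CO[Si](C)(C)C(C)(C)C)=C([Cr](Cl)Cl)/[C@@H](O[Si](C)(C)C(C)(C)C)CC(=C)[C@H]1O[C@H]1C[C@@]2(C)O[C@@H]2C=O | intermediate (not isolated)
21 | dichlorochromium 6-alkoxide of methyl (1R,2S,4R,5R,6S,8S)-8,13-bis(TBSO)-1,2:4,5-diepoxy-6-hydroxygermacra-7(11),10(14)-dien-12-oate (CO2Me cis to C6) | COC(=O)/C(CO[Si](C)(C)C(C)(C)C)=C1/[C@@H](O[Si](C)(C)C(C)(C)C)CC(=C)[C@H]2O[C@H]2C[C@@]2(C)O[C@@H]2[C@H]1O[Cr](Cl)Cl | intermediate (not isolated)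
22 | (1R,2S,4R,5R,6S,8S)-8,13-bis(TBSO)-1,2:4,5-diepoxygermacra-7(11),10(14)-dien-12,6-olide | CC(C)(C)[Si](C)(C)O[C@H]1CC(=C)[C@H]2O[C@H]2C[C@@]2(C)O[C@@H]2[C@H]2OC(=O)C(CO[Si](C)(C)C(C)(C)C)=C12 | intermediate
23 | (1R,2S,4R,5R,6S,8S)-1,2:4,5-diepoxy-8,13-dihydroxygermacra-7(11),10(14)-dien-12,6-olide | O[C@H]1CC(=C)[C@H]2O[C@H]2C[C@@]2(C)O[C@@H]2[C@H]2OC(=O)C(CO)=C12 | intermediate
24 | (1R,2S,4R,5R,6S,8S)-13-acetoxy-1,2:4,5-diepoxy-8-hydroxygermacra-7(11),10(14)-dien-12,6-olide | O[C@H]1CC(=C)[C@H]2O[C@H]2C[C@@]2(C)O[C@@H]2[C@H]2OC(=O)C(COC(C)=O)=C12 | intermediate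
25 | ethyl 2-(hydroxymethyl)prop-2-enoate | C=C(CO)C(=O)OCC | starting material
26 | ethyl 2-{[(tert-butyldimethylsilyl)oxy]methyl}prop-2-enoate | C=C(CO[Si](C)(C)C(C)(C)C)C(=O)OCC | intermediate
27 | 2-{[(tert-butyldimethylsilyl)oxy]methyl}prop-2-enoic acid | C=C(CO[Si](C)(C)C(C)(C)C)C(=O)O | intermediate
28 | mixed anhydride of 27 and 2,4,6-trichlorobenzoic acid | C=C(CO[Si](C)(C)C(C)(C)C)C(=O)OC(=O)c1c(Cl)cc(Cl)cc1Cl | intermediate (not isolated)
29 | (1R,2S,4R,5R,6S,8S)-13-acetoxy-8-[(2-{[(tert-butyldimethylsilyl)oxy]methyl}prop-2-enoyl)oxy]-1,2:4,5-diepoxygermacra-7(11),10(14)-dien-12,6-olide | C=C(CO[Si](C)(C)C(C)(C)C)C(=O)O[C@H]1CC(=C)[C@H]2O[C@H]2C[C@@]2(C)O[C@@H]2[C@H]2OC(=O)C(COC(C)=O)=C12 | intermediate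
30 | (1R,2S,4R,5R,6S,8S)-13-acetoxy-1,2:4,5-diepoxy-8-{[2-(hydroxymethyl)prop-2-enoyl]oxy}germacra-7(11),10(14)-dien-12,6-olide | C=C(CO)C(=O)O[C@H]1CC(=C)[C@H]2O[C@H]2C[C@@]2(C)O[C@@H]2[C@H]2OC(=O)C(COC(C)=O)=C12 | target

**Step count**
Total: 20 steps (14 on the main line; 6 for the building blocks 6, 14 and 27).
Longest linear sequence: 14 steps (1, 2, 4, 5, 9, 10, 11, 12, 13, 14, 15, 16, 19, 20).

**Three steps most likely to fail**

Step 14 (Ni/Cr closure with lactonisation). Risks: zerovalent nickel may ionise the vinyl oxirane instead of the triflate; the C8 silyl ether may oppose the oxirane in directing C6; oligomers may form. The fallback sets out from 16 and rejoins at 22, moving both epoxidations behind the ring closure. Compound 16 is oxidised with MnO2 (CH2Cl2, rt) to methyl (2Z,4S,7Z,10E)-4-(TBSO)-2-(TBSOCH2)-10-methyl-6-methylidene-12-oxo-3-(TfO)dodeca-2,7,10-trienoate F4. F4 is closed with CrCl2/NiCl2 in the presence of a Kishi-type chiral sulfonamide ligand, so that C6 is set by the ligand, to give (1Z,4E,6R,8S)-8,13-bis(TBSO)germacra-1,4,7(11),10(14)-tetraen-12,6-olide F5 (6R is only the CIP label for the same spatial arrangement as C6 of 22). F5 is then treated with the Shi ketone and KHSO5 (2.5 equiv). The E-4,5 alkene is attacked from its open outer face, syn to O6, because H6 lies in the alkene plane next to C15 and C7 blocks the inner face; this gives the 5,6-threo oxirane. The Z-1,2 alkene of the diene is epoxidised under catalyst control, giving 22.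

Step 1 (glyoxylate-ene with an enyne). Risks: the alkynyl-substituted alkene is less nucleophilic than the usual 1,1-disubstituted ene partners, and the product can react a second time. The fallback sets out from 1 and rejoins at 3, replacing the ene reaction by acylation and asymmetric reduction. Compound 1 is dimetalated at the methyl group and the alkyne (n-BuLi/KOtBu, THF–hexane, −78 °C) and added to excess diethyl oxalate at −78 °C, where the allylic end acylates to give ethyl 4-methylidene-2-oxohex-5-ynoate F1. Noyori transfer hydrogenation of the α-keto ester (RuCl[(S,S)-TsDPEN](p-cymene) or its antipode, whichever delivers the S alcohol; HCO2H/Et3N) gives 3.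

Step 12 (Shi epoxidation on the open chain). Risks: competing attack at the 1,1-disubstituted alkene, slow hydrolysis of the enol triflate in the pH 8 buffer, and moderate ee. The fallback sets out from 17 and rejoins at 22, making the C1–C2 oxirane only after the ring is closed and the triflate is gone. Compound 17 is oxidised (TEMPO, PhI(OAc)2) to methyl (2Z,4S,7Z)-4-(TBSO)-2-(TBSOCH2)-9-[(2R,3S)-3-formyl-2-methyloxiran-2-yl]-6-methylidene-3-(TfO)nona-2,7-dienoate F2. F2 is closed with CrCl2/NiCl2 as in step 14 to give (1Z,4R,5R,6S,8S)-8,13-bis(TBSO)-4,5-epoxygermacra-1,7(11),10(14)-trien-12,6-olide F3. The ring Z-alkene of F3 is then epoxidised with dimethyldioxirane (acetone, −20 °C) from the outer face of the ten-membered ring; the face must be checked by NOE, and the chiral ketone of step 12 is used instead if the ring alone selects the wrong one. This gives 22.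

**Further compounds**
F1 | step 1 | ethyl 4-methylidene-2-oxohex-5-ynoate | CCOC(=O)C(=O)CC(=C)C#C
F2 | step 12 | methyl (2Z,4S,7Z)-4-(TBSO)-2-(TBSOCH2)-9-[(2R,3S)-3-formyl-2-methyloxiran-2-yl]-6-methylidene-3-(TfO)nona-2,7-dienoate | COC(=O)/C(CO[Si](C)(C)C(C)(C)C)=C(OS(=O)(=O)C(F)(F)F)/[C@@H](O[Si](C)(C)C(C)(C)C)CC(=C)/C=C\C[C@@]1(C)O[C@@H]1C=O
F3 | step 12 | (1Z,4R,5R,6S,8S)-8,13-bis(TBSO)-4,5-epoxygermacra-1,7(11),10(14)-trien-12,6-olide | CC(C)(C)[Si](C)(C)O[C@H]1CC(=C)/C=C\C[C@@]2(C)O[C@@H]2[C@H]2OC(=O)C(CO[Si](C)(C)C(C)(C)C)=C12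
F4 | step 14 | methyl (2Z,4S,7Z,10E)-4-(TBSO)-2-(TBSOCH2)-10-methyl-6-methylidene-12-oxo-3-(TfO)dodeca-2,7,10-trienoate | COC(=O)/C(CO[Si](C)(C)C(C)(C)C)=C(OS(=O)(=O)C(F)(F)F)/[C@@H](O[Si](C)(C)C(C)(C)C)CC(=C)/C=C\C/C(C)=C/C=O
F5 | step 14 | (1Z,4E,6R,8S)-8,13-bis(TBSO)germacra-1,4,7(11),10(14)-tetraen-12,6-olide | CC(C)(C)[Si](C)(C)O[C@H]1CC(=C)/C=C\C/C(C)=C/[C@H]2OC(=O)C(CO[Si](C)(C)C(C)(C)C)=C12
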